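**Plan** (numbering: C1 = methyl-bearing quaternary fusion carbon, C2/C3 = ring CH2, C4 = isopropyl carbinol, C5 = fusion CH, C6 = acyloxy CH, C7 = CH2, C8 = methyl-bearing alkene carbon, C9 = alkene CH, C10 = ketone)
1. Retrosynthesis: cut the C6–O ester bond, then the C8=C9 alkene (opening the seven-membered ring), then the C4–isopropyl bond, and finally C5–C6 and C1–C10 together.
2. The double cut is possible because C1, C5 and C4 of the five-membered ring map onto the β-carbon, α-carbon and carbonyl carbon of 3-methylcyclopent-2-en-1-one: C1–C10 is a conjugate addition and C5–C6 an aldol of the enolate it leaves behind.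
3. Forward: the cyclopentane is bought as the enone; isopropenyl (C10, C9) and a C6–C8 ketal aldehyde are attached in one operation; the seven-membered ring is closed late by attack of C9 (as the C10 silyl enol ether) on the C8 ketal, followed by β-elimination to the enone.
4. Stereochemistry: C1 (S) from the chiral copper catalyst; C5 (S) and C6 (S) relayed from C1 in the aldol; C4 (R) from isopropyl addition anti to the C5 side chain; the trans ring fusion is the C1/C5 relationship set in step 4.

Key step: step 4

Assumption: the antipode of the chiral carbene ligand is chosen so that isopropenyl adds to the enone face giving (S)-C1; which antipode this is has to be fixed in a trial run on the simple conjugate adduct.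

Step 1
Reactants: 1 ethyl acetoacetate
Product: 2 ethyl 2-(2-methyl-1,3-dioxolan-2-yl)acetate
Conditions: ethylene glycol (1.5 equiv), TsOH·H2O (2 mol %), toluene, reflux, Dean–Stark
Reagents that add atoms: ethylene glycol, OCCO
Why: Acid-catalysed ketalisation with azeotropic removal of water masks the ketone (future C8) while the ester, which forms no ketal, is kept for the next step.

Step 2
Reactants: 2 ethyl 2-(2-methyl-1,3-dioxolan-2-yl)acetate
Product: 4 2-(2-methyl-1,3-dioxolan-2-yl)acetaldehyde, via aluminium hemiacetal 3 (not isolated)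
Conditions: DIBAL-H (1.05 equiv), CH2Cl2, −78 °C; MeOH, then aq. Rochelle salt
Reagents that add atoms: none
Why: Partial reduction of an ester with DIBAL-H at −78 °C should stop at the aldehyde level because the tetrahedral aluminium hemiacetal 3 does not collapse until the hydride has been destroyed in the work-up.

Step 3
Reactants: 5 2-bromopropene
Product: 6 isopropenylmagnesium bromide (ethereal solution, titrated before use)
Conditions: Mg turnings (I2-activated), Et2O, reflux
Reagents that add atoms: magnesium, [Mg]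
Why: Grignard reagent formation by insertion of magnesium into the vinylic C–Br bond is routine for 2-bromopropene, and diethyl ether is used because it is the solvent of the copper-catalysed step.

Step 4
Reactants: 7 3-methylcyclopent-2-en-1-one; 6 isopropenylmagnesium bromide; 4 2-(2-methyl-1,3-dioxolan-2-yl)acetaldehyde
Product: 9 (2S,3S)-2-[(1S)-1-hydroxy-2-(2-methyl-1,3-dioxolan-2-yl)ethyl]-3-methyl-3-(prop-1-en-2-yl)cyclopentan-1-one, via bromomagnesium enolate 8 (not isolated)
Conditions: Cu(OTf)2 (3 mol %), chiral hydroxyalkyl imidazolinium salt (NHC precursor, 4 mol %), 6 (1.1 equiv), Et2O, −30 °C, slow addition of 7; then 4 (1.3 equiv), −78 °C; aq. NH4Cl at −78 °C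
Reagents that add atoms: none
Why: A chiral NHC–copper(I) species formed in situ takes the isopropenyl group from the Grignard reagent and delivers it to the β-carbon C1 of the enone through a copper(III) intermediate, whose reductive elimination leaves bromomagnesium enolate 8, and this enolate is then intercepted at −78 °C by aldehyde 4. The closest known reaction type is the copper–carbene-catalysed asymmetric conjugate addition of Grignard reagents to β-methyl cyclic enones with electrophilic trapping of the magnesium enolate, i.e. a tandem conjugate addition–aldol three-component coupling. No ring is closed; the bonds made are C1–C10 and C5–C6. C1 is set by the ligand-controlled choice of enone face, C5 by approach of the aldehyde to the enolate face opposite the isopropenyl group (the larger of the two groups on the neighbouring quaternary carbon), and C6 by a chair-like Zimmerman–Traxler transition state in which the ring-locked (E)-enolate and an equatorial aldehyde substituent should lead to the anti aldol. The step needs 1,4- rather than 1,2-addition, which copper catalysis and slow addition of the enone secure, and C–C bond formation rather than proton transfer or retro-aldol at the enolate stage, which cold trapping and a cold quench secure.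

Step 5
Reactants: 9 aldol adduct
Product: 10 (2S,3S)-2-[(1S)-1-[(tert-butyldimethylsilyl)oxy]-2-(2-methyl-1,3-dioxolan-2-yl)ethyl]-3-methyl-3-(prop-1-en-2-yl)cyclopentan-1-one
Conditions: TBSOTf (1.2 equiv), 2,6-lutidine (2 equiv), CH2Cl2, −78 °C
Reagents that add atoms: tert-butyldimethylsilyl trifluoromethanesulfonate, CC(C)(C)[Si](C)(C)OS(=O)(=O)C(F)(F)F
Why: Silylation of the secondary alcohol with a silyl triflate and a hindered pyridine base is fast at −78 °C and too weakly basic to cause retro-aldol cleavage or epimerisation at C5.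

Step 6
Reactants: 10 silyl-protected ketone
Product: 11 (1R,2S,3S)-2-[(1S)-1-[(tert-butyldimethylsilyl)oxy]-2-(2-methyl-1,3-dioxolan-2-yl)ethyl]-3-methyl-1-(propan-2-yl)-3-(prop-1-en-2-yl)cyclopentan-1-ol
Conditions: iPrMgCl (3 equiv), anhydrous CeCl3 (3 equiv), THF, −78 → −20 °C; aq. NH4Cl
Reagents that add atoms: isopropylmagnesium chloride, CC(C)[Mg]Cl
Why: Organocerium 1,2-addition: the weakly basic isopropylcerium reagent should add to the hindered, enolisable C4 ketone without enolisation, β-elimination of the silyloxy group or β-hydride reduction, and it attacks the carbonyl face opposite the bulky C5 side chain, which places the new hydroxyl cis to that chain (4R).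

Step 7
Reactants: 11 tertiary alcohol
Product: 13 1-[(1S,2S,3R)-2-[(1S)-1-[(tert-butyldimethylsilyl)oxy]-2-(2-methyl-1,3-dioxolan-2-yl)ethyl]-3-hydroxy-1-methyl-3-(propan-2-yl)cyclopentyl]ethan-1-one, via secondary ozonide 12 (not isolated)
Conditions: O3, CH2Cl2, NaHCO3, −78 °C; then Me2S, −78 °C → rt
Reagents that add atoms: ozone, [O-][O+]=O
Why: Ozonolysis with reductive work-up (Criegee mechanism) cleaves the only C=C bond of 11 and turns the isopropenyl group into the C10 acetyl group, with C9 as its methyl, without touching a stereocentre.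

Step 8
Reactants: 13 methyl ketone
Product: 14 bis-silyl compound: C10 trimethylsilyl enol ether and C4 trimethylsilyl ether of 13
Conditions: LDA (2.5 equiv), THF, −78 °C; TMSCl (4 equiv), Et3N, −78 → 0 °C; non-aqueous work-up
Reagents that add atoms: chlorotrimethylsilane, C[Si](C)(C)Cl
Why: Kinetic enolate formation and O-silylation: the C9 methyl carries the only α-hydrogens of the only ketone (C1 is quaternary), so a single silyl enol ether can form, the tertiary lithium alkoxide at C4 is capped as its TMS ether in the same operation, and the ketal is inert to base.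

Step 9
Reactants: 14 bis-silyl compound
Product: 16 (3R,3aS,4S,8aS)-4-[(tert-butyldimethylsilyl)oxy]-6,8a-dimethyl-3-(propan-2-yl)-3-[(trimethylsilyl)oxy]-2,3,3a,4,5,8a-hexahydroazulen-8(1H)-one, via cyclised alkoxy ketone 15 (not isolated)
Conditions: TMSOTf (0.3 equiv), CH2Cl2, −78 °C; then DBU (3 equiv), −78 °C → rt
Reagents that add atoms: none
Why: Intramolecular Mukaiyama aldol-type addition: TMSOTf opens the dioxolane to an oxocarbenium ion at C8 that is captured by C9 of the silyl enol ether (7-enolendo-exo-trig closure in which only C9 is nucleophilic and only C8 electrophilic, with no basic enolate that could expel the C6 silyloxy group or attack C10), and DBU then removes the 2-silyloxyethoxy group of 15 by E1cB elimination across C9–C8 to give the conjugated enone with the trans ring fusion already fixed at C1/C5.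

Step 10
Reactants: 16 bis-silyl enone
Product: 17 (3R,3aS,4S,8aS)-3,4-dihydroxy-6,8a-dimethyl-3-(propan-2-yl)-2,3,3a,4,5,8a-hexahydroazulen-8(1H)-one
Conditions: HF·pyridine, pyridine, THF, 0 °C → rt
Reagents that add atoms: none
Why: Fluoride-mediated desilylation under buffered, weakly acidic conditions should cleave both Si–O bonds without base-induced vinylogous loss of the C6 oxygen or acid-induced dehydration of the C4 carbinol.

Step 11
Reactants: 17 diol; 18 3,4,5-trimethoxybenzoyl chloride
Product: 19 (3R,3aS,4S,8aS)-3-hydroxy-6,8a-dimethyl-8-oxo-3-(propan-2-yl)-1,2,3,3a,4,5,8,8a-octahydroazulen-4-yl 3,4,5-trimethoxybenzoate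
Conditions: pyridine, DMAP (0.2 equiv), CH2Cl2, 0 °C → rt
Reagents that add atoms: none
Why: DMAP-catalysed acylation (nucleophilic catalysis through the N-acylpyridinium ion) esterifies the secondary C6 hydroxyl with retention, since the C6–O bond is not broken, while the tertiary C4 hydroxyl is too hindered to react and the weak base avoids vinylogous elimination of the new ester.

**Compound list**
1 | ethyl acetoacetate (ethyl 3-oxobutanoate) | CCOC(=O)CC(C)=O | starting material
2 | ethyl 2-(2-methyl-1,3-dioxolan-2-yl)acetate | CCOC(=O)CC1(C)OCCO1 | intermediate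
3 | [1-ethoxy-2-(2-methyl-1,3-dioxolan-2-yl)ethoxy]bis(2-methylpropyl)aluminium, racemic at the hemiacetal carbon, formed in the flask | CCOC(CC1(C)OCCO1)O[Al](CC(C)C)CC(C)C | intermediate
4 | 2-(2-methyl-1,3-dioxolan-2-yl)acetaldehyde [3,3-(ethylenedioxy)butanal] | CC1(CC=O)OCCO1 | intermediate
5 | 2-bromopropene | CC(Br)=C | starting material
6 | isopropenylmagnesium bromide (prop-1-en-2-ylmagnesium bromide) | CC(=C)[Mg]Br | intermediate
7 | 3-methylcyclopent-2-en-1-one | CC1=CC(=O)CC1 | starting material
8 | bromomagnesium (3S)-3-methyl-3-(prop-1-en-2-yl)cyclopent-1-en-1-olate, formed in the flask | CC(=C)[C@@]1(C)CCC(O[Mg]Br)=C1 | intermediate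
9 | (2S,3S)-2-[(1S)-1-hydroxy-2-(2-methyl-1,3-dioxolan-2-yl)ethyl]-3-methyl-3-(prop-1-en-2-yl)cyclopentan-1-one (side chain trans to isopropenyl, anti aldol) | CC(=C)[C@@]1(C)CCC(=O)[C@@H]1[C@@H](O)CC2(C)OCCO2 | intermediate
10 | (2S,3S)-2-[(1S)-1-[(tert-butyldimethylsilyl)oxy]-2-(2-methyl-1,3-dioxolan-2-yl)ethyl]-3-methyl-3-(prop-1-en-2-yl)cyclopentan-1-one | CC(=C)[C@@]1(C)CCC(=O)[C@@H]1[C@@H](O[Si](C)(C)C(C)(C)C)CC2(C)OCCO2 | intermediate
11 | (1R,2S,3S)-2-[(1S)-1-[(tert-butyldimethylsilyl)oxy]-2-(2-methyl-1,3-dioxolan-2-yl)ethyl]-3-methyl-1-(propan-2-yl)-3-(prop-1-en-2-yl)cyclopentan-1-ol | CC(=C)[C@@]1(C)CC[C@@](O)(C(C)C)[C@@H]1[C@@H](O[Si](C)(C)C(C)(C)C)CC2(C)OCCO2 | intermediate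
12 | secondary ozonide of 11: the isopropenyl group replaced by a 3-methyl-1,2,4-trioxolan-3-yl group (either configuration at that carbon), other centres as in 11, formed in the flask | CC1(OCOO1)[C@@]2(C)CC[C@@](O)(C(C)C)[C@@H]2[C@@H](O[Si](C)(C)C(C)(C)C)CC3(C)OCCO3 | intermediate
13 | 1-[(1S,2S,3R)-2-[(1S)-1-[(tert-butyldimethylsilyl)oxy]-2-(2-methyl-1,3-dioxolan-2-yl)ethyl]-3-hydroxy-1-methyl-3-(propan-2-yl)cyclopentyl]ethan-1-one | CC(=O)[C@@]1(C)CC[C@@](O)(C(C)C)[C@@H]1[C@@H](O[Si](C)(C)C(C)(C)C)CC2(C)OCCO2 | intermediate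
14 | trimethyl{[(1R,2S,3S)-2-[(1S)-1-[(tert-butyldimethylsilyl)oxy]-2-(2-methyl-1,3-dioxolan-2-yl)ethyl]-3-methyl-1-(propan-2-yl)-3-[1-(trimethylsilyloxy)ethenyl]cyclopentyl]oxy}silane | C=C(O[Si](C)(C)C)[C@@]1(C)CC[C@@](O[Si](C)(C)C)(C(C)C)[C@@H]1[C@@H](O[Si](C)(C)C(C)(C)C)CC2(C)OCCO2 | intermediate
15 | (3R,3aS,4S,8aS)-4-[(tert-butyldimethylsilyl)oxy]-6,8a-dimethyl-3-(propan-2-yl)-3-[(trimethylsilyl)oxy]-6-[2-(trimethylsilyloxy)ethoxy]octahydroazulen-8(1H)-one, either configuration at C6 of the azulene skeleton, formed in the flask | CC(C)(C)[Si](C)(C)O[C@H]1CC(C)(OCCO[Si](C)(C)C)CC(=O)[C@@]2(C)CC[C@@](O[Si](C)(C)C)(C(C)C)[C@H]12 | intermediate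
16 | (3R,3aS,4S,8aS)-4-[(tert-butyldimethylsilyl)oxy]-6,8a-dimethyl-3-(propan-2-yl)-3-[(trimethylsilyl)oxy]-2,3,3a,4,5,8a-hexahydroazulen-8(1H)-one (trans-fused) | CC(C)(C)[Si](C)(C)O[C@H]1CC(C)=CC(=O)[C@@]2(C)CC[C@@](O[Si](C)(C)C)(C(C)C)[C@H]12 | intermediate
17 | (3R,3aS,4S,8aS)-3,4-dihydroxy-6,8a-dimethyl-3-(propan-2-yl)-2,3,3a,4,5,8a-hexahydroazulen-8(1H)-one | O[C@H]1CC(C)=CC(=O)[C@@]2(C)CC[C@@](O)(C(C)C)[C@H]12 | intermediate
18 | 3,4,5-trimethoxybenzoyl chloride | COc1cc(cc(OC)c1OC)C(Cl)=O | starting material
19 | (3R,3aS,4S,8aS)-3-hydroxy-6,8a-dimethyl-8-oxo-3-(propan-2-yl)-1,2,3,3a,4,5,8,8a-octahydroazulen-4-yl 3,4,5-trimethoxybenzoate | COc1cc(C(=O)O[C@H]2CC(C)=CC(=O)[C@@]3(C)CC[C@@](O)(C(C)C)[C@H]23)cc(OC)c1OC | target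

**Step count and risks**
Total: 11 steps. Longest linear sequence: 10 steps (1 → 2 → 4 → 9 → 10 → 11 → 13 → 14 → 16 → 17 → 19; steps 1, 2 and 4–11).

The three steps most likely to fail:

Step 4. Asymmetric induction on the flat five-membered enone may be low, the aldehyde may not discriminate well between the methyl and isopropenyl faces of the enolate, and proton transfer from the enolisable aldehyde or retro-aldol on warming may erode the adduct. The fallback separates the two bond formations. It sets out from 7 and 6: the same copper-catalysed addition is run with chlorotrimethylsilane present, so that the enolate is silylated as it forms and trimethyl{[(3S)-3-methyl-3-(prop-1-en-2-yl)cyclopent-1-en-1-yl]oxy}silane F1 can be isolated and its enantiomeric purity assessed. Methyllithium (THF, 0 °C) then cleaves the Si–O bond to lithium (3S)-3-methyl-3-(prop-1-en-2-yl)cyclopent-1-en-1-olate F2, which is cooled to −78 °C and treated with aldehyde 4 in a lithium aldol reaction. The route is rejoined at 9.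

Step 9. After ionisation of the ketal, loss of a proton to an enol ether or departure of the neighbouring C6 silyloxy group may outrun the seven-membered ring closure, and the base-induced elimination may continue with vinylogous loss of the C6 silyloxy group. The fallback closes the same C8–C9 bond under neutral, reductive conditions and sets out from 14.
- N-Bromosuccinimide (THF, −78 °C) should convert the silyl enol ether into 2-bromo-1-[(1S,2S,3R)-2-[(1S)-1-[(tert-butyldimethylsilyl)oxy]-2-(2-methyl-1,3-dioxolan-2-yl)ethyl]-1-methyl-3-(propan-2-yl)-3-[(trimethylsilyl)oxy]cyclopentyl]ethan-1-one F3.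
- PPTS in wet acetone then removes the ketal and the labile tertiary trimethylsilyl ether to give 2-bromo-1-[(1S,2S,3R)-2-[(1S)-1-[(tert-butyldimethylsilyl)oxy]-3-oxobutyl]-3-hydroxy-1-methyl-3-(propan-2-yl)cyclopentyl]ethan-1-one F4.
- Samarium diiodide (THF, −78 °C) reduces the C–Br bond to a samarium(III) enolate that adds to the C8 ketone in a Reformatsky-type aldol cyclisation, giving (3R,3aS,4S,8aS)-4-[(tert-butyldimethylsilyl)oxy]-3,6-dihydroxy-6,8a-dimethyl-3-(propan-2-yl)octahydroazulen-8(1H)-one F5.
- Methanesulfonyl chloride and triethylamine should convert the less hindered, β-keto tertiary alcohol into the 6-methanesulfonate of F5 F6 (not isolated), which loses methanesulfonate by E1cB elimination to give (3R,3aS,4S,8aS)-4-[(tert-butyldimethylsilyl)oxy]-3-hydroxy-6,8a-dimethyl-3-(propan-2-yl)-2,3,3a,4,5,8a-hexahydroazulen-8(1H)-one F7.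
- HF·pyridine, as in step 10, removes the remaining silyl group and the route is rejoined at 17.

Step 6. Enolisation with β-elimination of the silyloxy group, β-hydride reduction by the secondary organometallic, or attack from the wrong face (the isopropenyl group shields the face opposite the side chain) may compete with the desired addition. The fallback reverses the order of protection and addition and sets out from 9: excess isopropylmagnesium chloride and cerium chloride are applied to the unprotected aldol. The first equivalent forms the C6 alkoxide, which cannot be eliminated and holds the metal in a chelate with the C4 carbonyl, so that the face anti to the side chain remains the open one. This should give (1R,2S,3S)-2-[(1S)-1-hydroxy-2-(2-methyl-1,3-dioxolan-2-yl)ethyl]-3-methyl-1-(propan-2-yl)-3-(prop-1-en-2-yl)cyclopentan-1-ol F8. Selective silylation of its secondary hydroxyl (TBSOTf, 1.0 equiv, 2,6-lutidine, −78 °C) rejoins the route at 11.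

**Further compounds**
F1 | step 4 | trimethyl{[(3S)-3-methyl-3-(prop-1-en-2-yl)cyclopent-1-en-1-yl]oxy}silane | CC(=C)[C@@]1(C)CCC(O[Si](C)(C)C)=C1
F2 | step 4 | lithium (3S)-3-methyl-3-(prop-1-en-2-yl)cyclopent-1-en-1-olate | CC(=C)[C@@]1(C)CCC(O[Li])=C1
F3 | step 9 | 2-bromo-1-[(1S,2S,3R)-2-[(1S)-1-[(tert-butyldimethylsilyl)oxy]-2-(2-methyl-1,3-dioxolan-2-yl)ethyl]-1-methyl-3-(propan-2-yl)-3-[(trimethylsilyl)oxy]cyclopentyl]ethan-1-one | BrCC(=O)[C@@]1(C)CC[C@@](O[Si](C)(C)C)(C(C)C)[C@@H]1[C@@H](O[Si](C)(C)C(C)(C)C)CC2(C)OCCO2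
F4 | step 9 | 2-bromo-1-[(1S,2S,3R)-2-[(1S)-1-[(tert-butyldimethylsilyl)oxy]-3-oxobutyl]-3-hydroxy-1-methyl-3-(propan-2-yl)cyclopentyl]ethan-1-one | BrCC(=O)[C@@]1(C)CC[C@@](O)(C(C)C)[C@@H]1[C@@H](O[Si](C)(C)C(C)(C)C)CC(C)=O
F5 | step 9 | (3R,3aS,4S,8aS)-4-[(tert-butyldimethylsilyl)oxy]-3,6-dihydroxy-6,8a-dimethyl-3-(propan-2-yl)octahydroazulen-8(1H)-one, either configuration at C6 | CC(C)(C)[Si](C)(C)O[C@H]1CC(C)(O)CC(=O)[C@@]2(C)CC[C@@](O)(C(C)C)[C@H]12
F6 | step 9 | 6-methanesulfonate of F5 | CC(C)(C)[Si](C)(C)O[C@H]1CC(C)(OS(C)(=O)=O)CC(=O)[C@@]2(C)CC[C@@](O)(C(C)C)[C@H]12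
F7 | step 9 | (3R,3aS,4S,8aS)-4-[(tert-butyldimethylsilyl)oxy]-3-hydroxy-6,8a-dimethyl-3-(propan-2-yl)-2,3,3a,4,5,8a-hexahydroazulen-8(1H)-one | CC(C)(C)[Si](C)(C)O[C@H]1CC(C)=CC(=O)[C@@]2(C)CC[C@@](O)(C(C)C)[C@H]12
F8 | step 6 | (1R,2S,3S)-2-[(1S)-1-hydroxy-2-(2-methyl-1,3-dioxolan-2-yl)ethyl]-3-methyl-1-(propan-2-yl)-3-(prop-1-en-2-yl)cyclopentan-1-ol | CC(=C)[C@@]1(C)CC[C@@](O)(C(C)C)[C@@H]1[C@@H](O)CC2(C)OCCO2
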